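The numbers stand for no real mixture; the result is computed.

In a one-step world substrate would become target and stay target; here a second step eats the target, so the share depends on how long the target has stood.

    free enzyme → unfolded enzyme (k1 = 1.2 × 10⁻⁵ s⁻¹, Ea1 = 214 kJ mol⁻¹)
    substrate + free enzyme → target + free enzyme, rate k2*[substrate]*[free enzyme]/(1 + ([substrate]/Km2)) (Km2 = 0.050 M, k2 = 130 M⁻¹ s⁻¹, Ea2 = 38.0 kJ mol⁻¹)
    2 free enzyme ⇌ resting dimer, settled at all times (K3 = 64000 M⁻¹, ΔH3 = −12.0 kJ mol⁻¹)
    substrate + target → side product (k4 = 0.0054 M⁻¹ s⁻¹, Ea4 = 47.0 kJ mol⁻¹)
    free enzyme + impurity → spent catalyst (k5 = 1700 M⁻¹ s⁻¹, Ea5 = 39.0 kJ mol⁻¹)
    (constants at 37 °C)

- noon: substrate 0.050 M; free enzyme 7.0 µM; impurity 7.3 µM; temperature 37 °C; time 1.0 h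
- spring: substrate 0.050 M; free enzyme 7.0 µM; impurity 7.3 µM; temperature 17 °C; time 1.0 h

- percent here means substrate units held: one side product counts as two
- where a step has two of a species, its rate is k times that concentration squared, and two are used at each turn
- constants are those at 37 °C; use the activation energies and enthalpies for any other temperature

- which flask leads in share of target in all that became target or side product ("all alike" within 1.5 percentage points) (noon / spring / all alike)
- share of target in all that became target or side product, noon
- share of target in all that became target or side product, spring

I count turnovers on a ladder of clocks, fastest first, starting with noon. The resting dimer needs no clock, since it is kept at balance. At the charged substrate one enzyme makes a target every 0.308 s. While the impurity stands at its charge, the enzyme meets it about every 80.6 s, so at the start it makes some 262 turnovers per meeting. Each meeting uses up one of each, so the meetings slow as both fall, and this figure holds for the start of the run and not for an enzyme's whole life. Steps 2 and 5 both speed up by 2.8 between spring and noon, which leaves that starting figure alike in the two flasks. Next, one target lasts 1.03 h against the substrate, about the length of the run; step 4 is pseudo-first-order in target while the substrate stays near its charge. Slowest is unfolding, at 23.1 h, and at noon it makes no difference.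

On the target's clock, then, the first meeting with the impurity comes early, so I picture noon as target laid down mostly early and slowly eaten. So I carry one number, the turns of the target, 0.972 at noon: step 4's constant times the charged substrate times the time. After that many turns a fraction f, e to the minus the turns, survives. Each lost target sits in a side product holding two units, so the share is f / (f + 2(1 − f)). That gives 23.3 % at noon. Step 4 slows by 3.5 in spring, so there the turns are 0.277 and the share is 61.1 %. These figures date every target from the first moment and hold the substrate at its charge, so I take them as low marks.

The forecast says spring, with 35 % at noon and 72 % in spring, both above my figures; its ground is that “the outcome depends on how much of it is then lost to side product over the hour”.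

The simulation gives spring in the lead, with 34.5 % at noon and 72.4 % in spring.

The temperature's effect on step 4 is the largest single effect among those tried: the difference noon minus spring is −38 percentage points with it and −2.8 points without it. Read back through the same formula, the noon share means 0.667 turns, against 0.972 counted. The neighbour of noon charged with 4.2 × 10⁻⁶ M of free enzyme keeps 95 % of its substrate and 43 % of its impurity, and its share of 26.0 % lies nearer 23.3 % than noon's does.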